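The synthesis rests on disconnecting lactone E at its C18–C19 bond and its acyl C–O bond. This α-methyl-γ-butyrolactone is joined through its O–CH carbon (C18) to the N–CH carbon (C3) of ring B, which is the retron of a 2-carboxyallyl anion adding to a C3 aldehyde. One zinc-mediated reaction with ethyl 2-(bromomethyl)acrylate forms C18–C19, sets C18 and closes ring E as its α-methylene lactone. The precursor is the tetracyclic ene-lactam aldehyde (rings A–D, O11 silyl ether), built from a quinone monoketal by asymmetric ethyl addition, Negishi coupling with a serine-derived alkylzinc, Ireland–Claisen rearrangement and epoxy-acid lactonisation.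

Key step: step 18

Remark: locants are N4, C3 (N–CH), C2, C1 (spiro carbon), C9a/C9 (enamine carbons), C5–C8 (azepine chain), C10 (CH–Et), C11 (CH–O), C12, C13/C14/C15 (lactone D CH, C=O, CH3) and C18–C22 (lactone E); rings are A azepine, B pyrrolidine, C carbocycle, D spiro lactone, E pendant lactone. The C2–C3–C18 unit needs only three carbons and is taken from L-serine (its CH2O becomes C18, which gives 3R). Compounds 1, 4, 19 and 29 are assumed to be purchasable.

Step 1
Reactants: 1 4,4-dimethoxycyclohexa-2,5-dien-1-one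
Product: 2 (S)-5-ethyl-4,4-dimethoxycyclohex-2-en-1-one
Conditions: Et2Zn, Cu(OTf)2 (2 mol %), BINOL-derived N,N-bis(1-phenylethyl)phosphoramidite (4 mol %), toluene, −25 °C
Reagents that add atoms: diethylzinc, CC[Zn]CC
Why: Copper-catalysed asymmetric conjugate addition of a dialkylzinc with a chiral phosphoramidite is established on this quinone monoketal; it breaks the symmetry of the dienone and sets C10, the ligand antipode being the one that gives the (S)-product.

Step 2
Reactants: 2 (S)-5-ethyl-4,4-dimethoxycyclohex-2-en-1-one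
Product: 3 (S)-5-ethyl-2-iodo-4,4-dimethoxycyclohex-2-en-1-one
Conditions: I2, pyridine, CH2Cl2, 0 °C → rt
Reagents that add atoms: iodine, II
Why: Pyridine-promoted α-iodination of an enone (conjugate addition of pyridine, iodination of the enolate, elimination) puts iodine on the α-vinyl carbon that becomes C1, and the ketal tolerates the mild base.

Step 3
Reactants: 4 N-Boc-O-benzyl-L-serinol
Product: 5 tert-butyl N-[(2S)-1-(benzyloxy)-3-iodopropan-2-yl]carbamate
Conditions: PPh3, I2, imidazole, CH2Cl2, 0 °C → rt
Reagents that add atoms: iodine, II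
Why: Appel iodination of the primary alcohol; the carbamate-bearing stereocentre is not touched and only its descriptor changes.

Step 4
Reactants: 5 serinol-derived iodide; 3 iodoenone
Product: 7 C1-alkylated enone (Boc-amino benzyl ether side chain), via alkylzinc iodide 6 (not isolated)
Conditions: Zn dust (TMSCl-activated), DMF, rt; then 3, Pd2(dba)3 (2.5 mol %), SPhos (10 mol %), rt
Reagents that add atoms: none
Why: Zinc insertion gives a carbamate-coordinated β-amido alkylzinc iodide, and Negishi sp3–sp2 coupling with the activated α-iodoenone forms C1–C2 without touching a stereocentre.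

Step 5
Reactants: 7 C1-alkylated enone
Product: 8 cis-allylic alcohol (9a-OH cis to 10-ethyl)
Conditions: NaBH4, CeCl3·7H2O, MeOH, −78 °C
Reagents that add atoms: none
Why: Luche 1,2-reduction; hydride should add anti to the C10 ethyl group as with 5-substituted cyclohexenones, so the 9a-hydroxyl comes out cis to ethyl.

Step 6
Reactants: 8 cis-allylic alcohol
Product: 9 trans-allylic propanoate (C9a inverted)
Conditions: EtCO2H, PPh3, DIAD, toluene, 0 °C → rt
Reagents that add atoms: propanoic acid, CCC(=O)O
Why: Mitsunobu esterification replaces the activated hydroxyl by propanoate with SN2 inversion at C9a, which puts the ester oxygen trans to ethyl, on the face to which the later sigmatropic shift must deliver C13.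

Step 7
Reactants: 9 trans-allylic propanoate
Product: 10 γ-propanoyloxy enone (C11 ketone)
Conditions: PPTS (cat.), acetone–H2O, 40 °C
Reagents that add atoms: water, O
Why: Acid-catalysed hydrolysis of the allylic dimethyl ketal gives the conjugated C11 ketone as a γ-acyloxy enone, a stable compound class, and PPTS spares the Boc group and the ester.

Step 8
Reactants: 10 γ-propanoyloxy enone
Product: 11 C11 allylic alcohol (11-OH trans to ethyl)
Conditions: NaBH4, CeCl3·7H2O, MeOH, −78 °C
Reagents that add atoms: none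
Why: Luche reduction of a 6-alkylcyclohexenone; axial hydride delivery with the ethyl group equatorial should give the alcohol trans to ethyl (hence cis to the C9a ester), which sets C11.

Step 9
Reactants: 11 C11 allylic alcohol
Product: 12 C11 TBS ether propanoate
Conditions: TBSCl, imidazole, DMAP (cat.), DMF, 40 °C
Reagents that add atoms: tert-butyldimethylsilyl chloride, CC(C)(C)[Si](C)(C)Cl
Why: Standard silylation of a secondary allylic alcohol; the chloride/imidazole protocol avoids silyl triflate, which would attack the Boc group.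

Step 10
Reactants: 12 C11 TBS ether propanoate
Product: 15 13-epi γ,δ-unsaturated acid, via (Z)-silyl ketene acetal 13 (not isolated), via silyl ester 14 (not isolated)
Conditions: LDA (2.3 equiv), THF–DMPU, −78 °C; TMSCl; then 60 °C; H3O+ work-up
Reagents that add atoms: none
Why: Ireland–Claisen rearrangement: the suprafacial [3,3] shift carries the propanoate α-carbon from O9a to the same face of C12 (sets C12, trans to ethyl) and moves the alkene to C1=C9a; the (Z)-ketene acetal, through the boat-like array usual for cyclohexenyl esters, should place the C13 methyl anti to C11 (13-epi), which step 15 corrects.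

Step 11
Reactants: 15 13-epi γ,δ-unsaturated acid
Product: 17 hydroxy lactone (ring D closed; 9a-OH), via epoxy acid 16 (not isolated)
Conditions: mCPBA, CH2Cl2, 0 °C → rt; CSA (cat.)
Reagents that add atoms: 3-chloroperoxybenzoic acid, OOC(=O)c1cccc(Cl)c1
Why: Prilezhaev epoxidation should occur anti to the pseudoaxial C12 side chain, and the carboxylic acid then opens the epoxide at tertiary C1 with inversion in a 5-exo mode (only the anti epoxide can lactonise), so lactone D is cis-fused with O1 cis to C13 and C2 trans, which sets C1.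

Step 12
Reactants: 17 hydroxy lactone
Product: 18 keto lactone
Conditions: DMP, NaHCO3, CH2Cl2, rt
Reagents that add atoms: none
Why: Dess–Martin oxidation of the secondary alcohol gives the C9a ketone; C1 is quaternary, so the α-acyloxy ketone cannot epimerise.

Step 13
Reactants: 18 keto lactone; 19 tert-butyl 4-iodobutanoate
Product: 21 C9-alkylated keto lactone (tert-butyl ester arm), via dilithio enolate 20 (not isolated)
Conditions: LiHMDS (2.1 equiv), THF, −78 °C; then 19, DMPU, −78 → −20 °C
Reagents that add atoms: none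
Why: Enolate alkylation: with C1 quaternary only C9 can enolise, the carbamate N–H takes the first equivalent of base, and the primary iodide should alkylate carbon anti to the ethyl group (the C9 configuration is erased in step 14).

Step 14
Reactants: 21 C9-alkylated keto lactone
Product: 24 13-epi ene-lactam benzyl ether (rings A–D), via keto amino acid 22 (not isolated), via cyclic imino acid 23 (not isolated)
Conditions: TMSOTf, 2,6-lutidine, CH2Cl2, 0 °C → rt; MeOH; then DIC, HOAt, iPr2NEt, CH2Cl2, rt
Reagents that add atoms: none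
Why: Silyl triflate cleaves the Boc and tert-butyl ester groups without protic acid that would endanger the silyl ether, the freed amine condenses with the C9a ketone to the five-membered cyclic imine (ring B), and carbodiimide-mediated N-acylation by the C5 acid with loss of the C9 proton closes ring A as the ene-lactam (imine–enamine acylation).

Step 15
Reactants: 24 13-epi ene-lactam benzyl ether
Product: 26 ene-lactam benzyl ether (natural C13), via lithium enolate 25 (not isolated)
Conditions: LDA, THF, −78 → −40 °C; AcOH, −78 °C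
Reagents that add atoms: none
Why: Kinetic protonation of the lactone enolate (the lactone C–H is more acidic than the lactam C–H): the planar C13 should take its proton from the open face, away from ring C and the axial 11-silyloxy group, so the methyl group ends up cis to C11 as in the target.

Step 16
Reactants: 26 ene-lactam benzyl ether
Product: 27 ene-lactam primary alcohol
Conditions: H2 (1 atm), Pd(OH)2/C, EtOAc, rt
Reagents that add atoms: none
Why: Hydrogenolysis of the benzyl ether; the tetrasubstituted enamide alkene and the silyl ether are inert.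

Step 17
Reactants: 27 ene-lactam primary alcohol
Product: 28 tetracyclic ene-lactam aldehyde (silyl ether)
Conditions: DMP, NaHCO3, CH2Cl2, 0 °C → rt
Reagents that add atoms: none
Why: Dess–Martin oxidation gives the α-amido aldehyde under buffered, non-basic conditions, the acylated nitrogen limits enolisation at C3, and the aldehyde is used at once.

Step 18
Reactants: 28 tetracyclic ene-lactam aldehyde; 29 ethyl 2-(bromomethyl)acrylate
Product: 32 pentacyclic α-methylene lactone (ene-lactam silyl ether), via allylzinc bromide 30 (not isolated), via zinc alkoxide 31 (not isolated)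
Conditions: Zn dust (activated), THF, 50 °C
Reagents that add atoms: none
Why: Zinc inserts into the allylic C–Br bond of 29, and the 2-(ethoxycarbonyl)allylzinc bromide 30 adds to the aldehyde through a six-membered chair array with allylic transposition, forming C18–C19. This is the known Barbier-type synthesis of α-methylene-γ-butyrolactones from 2-(bromomethyl)acrylates and aldehydes. Ring E then closes by 5-exo-trig acyl substitution of the zinc alkoxide 31 on the ethyl ester, with loss of ethoxide. C18 is set by the adjacent C3 centre: with the C3–N bond held anti to the incoming allyl group (non-chelation mode), attack past H3 should give the anti N/O relation (18S). The step needs this facial selectivity and no epimerisation at C3; the nitrogen is a conjugated, non-basic ene-lactam nitrogen that binds zinc poorly and does not promote enolisation of the aldehyde. Lactone D, the silyl ether and the ene-lactam are inert to allylzinc in THF.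

Step 19
Reactants: 32 pentacyclic α-methylene lactone
Product: 33 α-methyl lactone lactam (silyl ether)
Conditions: H2 (1 atm), RhCl(PPh3)3 (10 mol %), toluene–EtOH, rt
Reagents that add atoms: none
Why: Homogeneous hydrogenation with RhCl(PPh3)3 reduces only the 1,1-disubstituted exocyclic alkene, from the face opposite the C18 substituent, which sets C20 with methyl cis to that substituent; the tetrasubstituted enamide is left.

Step 20
Reactants: 33 α-methyl lactone lactam
Product: 34 O11-silylated target amine
Conditions: Zn(OAc)2 (10 mol %), (EtO)3SiH, THF, 40 °C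
Reagents that add atoms: none
Why: Zinc-catalysed hydrosilylation of the tertiary lactam to the amine is chemoselective over lactones and silyl ethers and gives the enamine of the target.

Step 21
Reactants: 34 O11-silylated target amine
Product: 35 target CNP0154902.3
Conditions: HF·pyridine, pyridine, THF, 0 °C → rt
Reagents that add atoms: none
Why: Fluoride desilylation under buffered, non-basic conditions should free the C11 hydroxyl without acyl migration of lactone D from O1 to O11.

Compound list

1 | 4,4-dimethoxycyclohexa-2,5-dien-1-one | COC1(OC)C=CC(=O)C=C1 | starting material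
2 | (S)-5-ethyl-4,4-dimethoxycyclohex-2-en-1-one | CC[C@H]1CC(=O)C=CC1(OC)OC | intermediate
3 | (S)-5-ethyl-2-iodo-4,4-dimethoxycyclohex-2-en-1-one | CC[C@H]1CC(=O)C(I)=CC1(OC)OC | intermediate
4 | tert-butyl N-[(2R)-1-(benzyloxy)-3-hydroxypropan-2-yl]carbamate (N-Boc-O-benzyl-L-serinol) | CC(C)(C)OC(=O)N[C@@H](COCc1ccccc1)CO | starting material
5 | tert-butyl N-[(2S)-1-(benzyloxy)-3-iodopropan-2-yl]carbamate | CC(C)(C)OC(=O)N[C@@H](COCc1ccccc1)CI | intermediate
6 | [(2S)-3-(benzyloxy)-2-(Boc-amino)propyl]zinc iodide | CC(C)(C)OC(=O)N[C@@H](COCc1ccccc1)C[Zn]I | intermediate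
7 | 2-[(2R)-3-(benzyloxy)-2-(Boc-amino)propyl]-(5S)-5-ethyl-4,4-dimethoxycyclohex-2-en-1-one | CC[C@H]1CC(=O)C(C[C@H](COCc2ccccc2)NC(=O)OC(C)(C)C)=CC1(OC)OC | intermediate
8 | allylic alcohol from 7, 9a-OH cis to the 10-ethyl group | CC[C@H]1C[C@@H](O)C(C[C@H](COCc2ccccc2)NC(=O)OC(C)(C)C)=CC1(OC)OC | intermediate
9 | propanoate with inverted C9a, ester oxygen trans to ethyl | CC[C@H]1C[C@H](OC(=O)CC)C(C[C@H](COCc2ccccc2)NC(=O)OC(C)(C)C)=CC1(OC)OC | intermediate
10 | γ-propanoyloxy enone with the C11 ketone | CC[C@H]1C[C@H](OC(=O)CC)C(C[C@H](COCc2ccccc2)NC(=O)OC(C)(C)C)=CC1=O | intermediate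
11 | C11 allylic alcohol, 11-OH trans to ethyl and cis to the C9a propanoate | CC[C@H]1C[C@H](OC(=O)CC)C(C[C@H](COCc2ccccc2)NC(=O)OC(C)(C)C)=C[C@@H]1O | intermediate
12 | C11 TBS ether of 11 | CC[C@H]1C[C@H](OC(=O)CC)C(C[C@H](COCc2ccccc2)NC(=O)OC(C)(C)C)=C[C@@H]1O[Si](C)(C)C(C)(C)C | intermediate
13 | (Z)-trimethylsilyl ketene acetal of 12 (methyl cis to OSiMe3; N-silylated carbamate) | CC[C@H]1C[C@H](O/C(O[Si](C)(C)C)=C/C)C(C[C@H](COCc2ccccc2)N([Si](C)(C)C)C(=O)OC(C)(C)C)=C[C@@H]1O[Si](C)(C)C(C)(C)C | intermediate
14 | trimethylsilyl ester of the rearranged acid (N-silylated) | CC[C@H]1CC=C(C[C@H](COCc2ccccc2)N([Si](C)(C)C)C(=O)OC(C)(C)C)[C@H]([C@H](C)C(=O)O[Si](C)(C)C)[C@@H]1O[Si](C)(C)C(C)(C)C | intermediate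
15 | γ,δ-unsaturated acid, C1=C9a alkene, C12 side chain cis to 11-OTBS, 13-epi methyl | CC[C@H]1CC=C(C[C@H](COCc2ccccc2)NC(=O)OC(C)(C)C)[C@H]([C@H](C)C(=O)O)[C@@H]1O[Si](C)(C)C(C)(C)C | intermediate
16 | epoxy acid, C1–C9a epoxide anti to the C12 side chain | CC[C@H]1C[C@H]2O[C@@]2(C[C@H](COCc3ccccc3)NC(=O)OC(C)(C)C)[C@H]([C@H](C)C(=O)O)[C@@H]1O[Si](C)(C)C(C)(C)C | intermediate
17 | hydroxy lactone, cis-fused lactone D on O1, 9a-OH trans to O1, 13-epi | CC[C@H]1C[C@@H](O)[C@]2(C[C@H](COCc3ccccc3)NC(=O)OC(C)(C)C)OC(=O)[C@@H](C)[C@@H]2[C@@H]1O[Si](C)(C)C(C)(C)C | intermediate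
18 | keto lactone (C9a ketone), 13-epi | CC[C@H]1CC(=O)[C@]2(C[C@H](COCc3ccccc3)NC(=O)OC(C)(C)C)OC(=O)[C@@H](C)[C@@H]2[C@@H]1O[Si](C)(C)C(C)(C)C | intermediate
19 | tert-butyl 4-iodobutanoate | CC(C)(C)OC(=O)CCCI | starting material
20 | dilithio species of 18 (C9 enolate, N-lithio carbamate) | CC[C@H]1C=C(O[Li])[C@]2(C[C@H](COCc3ccccc3)N([Li])C(=O)OC(C)(C)C)OC(=O)[C@@H](C)[C@@H]2[C@@H]1O[Si](C)(C)C(C)(C)C | intermediate
21 | C9-alkylated keto lactone, tert-butyl butanoate arm trans to ethyl, 13-epi | CC[C@H]1[C@H](CCCC(=O)OC(C)(C)C)C(=O)[C@]2(C[C@H](COCc3ccccc3)NC(=O)OC(C)(C)C)OC(=O)[C@@H](C)[C@@H]2[C@@H]1O[Si](C)(C)C(C)(C)C | intermediate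
22 | keto amino acid from 21 (free amine, free C5 acid) | CC[C@H]1[C@H](CCCC(=O)O)C(=O)[C@]2(C[C@H](COCc3ccccc3)N)OC(=O)[C@@H](C)[C@@H]2[C@@H]1O[Si](C)(C)C(C)(C)C | intermediate
23 | cyclic imino acid (ring B closed as C9a=N) | CC[C@H]1[C@H](CCCC(=O)O)C2=N[C@@H](COCc3ccccc3)C[C@]23OC(=O)[C@@H](C)[C@@H]3[C@@H]1O[Si](C)(C)C(C)(C)C | intermediate
24 | tetracyclic ene-lactam, C18 benzyl ether, 11-OTBS, 13-epi | CC[C@H]1C2=C3N(C(=O)CCC2)[C@@H](COCc4ccccc4)C[C@]32OC(=O)[C@@H](C)[C@@H]2[C@@H]1O[Si](C)(C)C(C)(C)C | intermediate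
25 | lithium enolate of lactone D | CC[C@H]1C2=C3N(C(=O)CCC2)[C@@H](COCc4ccccc4)C[C@]32OC(O[Li])=C(C)[C@@H]2[C@@H]1O[Si](C)(C)C(C)(C)C | intermediate
26 | tetracyclic ene-lactam, C18 benzyl ether, 11-OTBS, natural C13 (methyl cis to C11) | CC[C@H]1C2=C3N(C(=O)CCC2)[C@@H](COCc4ccccc4)C[C@]32OC(=O)[C@H](C)[C@@H]2[C@@H]1O[Si](C)(C)C(C)(C)C | intermediate
27 | tetracyclic ene-lactam primary alcohol | CC[C@H]1C2=C3N(C(=O)CCC2)[C@@H](CO)C[C@]32OC(=O)[C@H](C)[C@@H]2[C@@H]1O[Si](C)(C)C(C)(C)C | intermediate
28 | tetracyclic ene-lactam aldehyde (silyl ether), key-step precursor | CC[C@H]1C2=C3N(C(=O)CCC2)[C@@H](C=O)C[C@]32OC(=O)[C@H](C)[C@@H]2[C@@H]1O[Si](C)(C)C(C)(C)C | intermediate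
29 | ethyl 2-(bromomethyl)acrylate | C=C(CBr)C(=O)OCC | starting material
30 | [2-(ethoxycarbonyl)allyl]zinc bromide | C=C(C[Zn]Br)C(=O)OCC | intermediate
31 | zinc alkoxide of the (18S)-hydroxy ester adduct | CC[C@H]1C2=C3N(C(=O)CCC2)[C@@H]([C@@H](O[Zn]Br)CC(=C)C(=O)OCC)C[C@]32OC(=O)[C@H](C)[C@@H]2[C@@H]1O[Si](C)(C)C(C)(C)C | intermediate
32 | pentacyclic α-methylene lactone (ene-lactam, silyl ether), key-step product | CC[C@H]1C2=C3N(C(=O)CCC2)[C@@H]([C@@H]2CC(=C)C(=O)O2)C[C@]32OC(=O)[C@H](C)[C@@H]2[C@@H]1O[Si](C)(C)C(C)(C)C | intermediate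
33 | pentacyclic lactam with saturated lactone E (20-methyl cis to the C18 substituent), silyl ether | CC[C@H]1C2=C3N(C(=O)CCC2)[C@@H]([C@@H]2C[C@H](C)C(=O)O2)C[C@]32OC(=O)[C@H](C)[C@@H]2[C@@H]1O[Si](C)(C)C(C)(C)C | intermediate
34 | O11-TBS ether of the target (tertiary enamine) | CC[C@H]1C2=C3N(CCCC2)[C@@H]([C@@H]2C[C@H](C)C(=O)O2)C[C@]32OC(=O)[C@H](C)[C@@H]2[C@@H]1O[Si](C)(C)C(C)(C)C | intermediate
35 | CNP0154902.3 | CC[C@H]1C2=C3N(CCCC2)[C@@H]([C@@H]2C[C@H](C)C(=O)O2)C[C@]32OC(=O)[C@H](C)[C@@H]2[C@@H]1O | target

Total step count: 21. Longest linear sequence: 20 steps (steps 1, 2 and 4–21; step 3 is a one-step side branch).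

Steps most likely to fail

Step 13. The risk is slow C-alkylation of the hindered C9 enolate by an unactivated iodide, with N-alkylation of the lithiated carbamate and proton exchange competing. The fallback sets out from 18: allylation (LiHMDS, allyl bromide) gives the C9-allyl keto lactone F1. TMSOTf/2,6-lutidine then MeOH gives the cyclic imine F2. Acryloyl chloride/Et3N gives the N-acryloyl enamide F3. Ring-closing metathesis with second-generation Grubbs catalyst closes ring A as the unsaturated ene-lactam F4. H2/RhCl(PPh3)3 then saturates its disubstituted C6=C7 alkene, and the route is rejoined at 24.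

Step 15. The risk is proton delivery to both faces of the enolate, or proton return before the hindered 13-H is fully removed, leaving the 13-epi methyl. The fallback sets out from 24: LDA then CBr4 brominates the enolate from the open face to give the α-bromo lactone F5, with the methyl group pushed toward ring C. Bu3SnH/AIBN then replaces bromine by hydrogen, delivered to the planar radical from the same open face by the bulky stannane, and the route is rejoined at 26.

Step 18. The risk is attack on the other aldehyde face if the lactam carbonyl chelates zinc, or partial epimerisation at C3 before addition. The fallback sets out from 28: zinc with 29 in THF–aqueous NH4Cl at room temperature stops at the open hydroxy ester F6, as both C18 epimers. Dess–Martin oxidation gives the keto ester F7. CBS reduction, with the catalyst antipode that gives 18S, returns the single hydroxy ester F8 under reagent control. PPTS in warm toluene then closes ring E, and the route is rejoined at 32.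

Further compounds

F1 | step 13 | C9-allyl keto lactone | CC[C@H]1[C@H](CC=C)C(=O)[C@]2(C[C@H](COCc3ccccc3)NC(=O)OC(C)(C)C)OC(=O)[C@@H](C)[C@@H]2[C@@H]1O[Si](C)(C)C(C)(C)C
F2 | step 13 | cyclic imine with C9-allyl group | CC[C@H]1[C@H](CC=C)C2=N[C@@H](COCc3ccccc3)C[C@]23OC(=O)[C@@H](C)[C@@H]3[C@@H]1O[Si](C)(C)C(C)(C)C
F3 | step 13 | N-acryloyl enamide | CC[C@H]1C(CC=C)=C2N(C(=O)C=C)[C@@H](COCc3ccccc3)C[C@]23OC(=O)[C@@H](C)[C@@H]3[C@@H]1O[Si](C)(C)C(C)(C)C
F4 | step 13 | unsaturated ene-lactam (C6=C7) | CC[C@H]1C2=C3N(C(=O)C=CC2)[C@@H](COCc4ccccc4)C[C@]32OC(=O)[C@@H](C)[C@@H]2[C@@H]1O[Si](C)(C)C(C)(C)C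
F5 | step 15 | α-bromo lactone | CC[C@H]1C2=C3N(C(=O)CCC2)[C@@H](COCc4ccccc4)C[C@]32OC(=O)[C@@](C)(Br)[C@@H]2[C@@H]1O[Si](C)(C)C(C)(C)C
F6 | step 18 | open hydroxy ester (C18 epimers) | CC[C@H]1C2=C3N(C(=O)CCC2)[C@@H](C(O)CC(=C)C(=O)OCC)C[C@]32OC(=O)[C@H](C)[C@@H]2[C@@H]1O[Si](C)(C)C(C)(C)C
F7 | step 18 | C18 keto ester | CC[C@H]1C2=C3N(C(=O)CCC2)[C@@H](C(=O)CC(=C)C(=O)OCC)C[C@]32OC(=O)[C@H](C)[C@@H]2[C@@H]1O[Si](C)(C)C(C)(C)C
F8 | step 18 | (18S)-hydroxy ester | CC[C@H]1C2=C3N(C(=O)CCC2)[C@@H]([C@@H](O)CC(=C)C(=O)OCC)C[C@]32OC(=O)[C@H](C)[C@@H]2[C@@H]1O[Si](C)(C)C(C)(C)C
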